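**Retrosynthetic overview**

- Target 21 comes from ester 20 by saponification. 20 comes from a B-alkyl Suzuki–Miyaura coupling of the (S)-2-vinylchroman 12 with the (E)-vinyl iodide 18 (side-chain bond C2'–C3'). 18 is made from pent-4-yn-1-ol 13 by carboalumination and Wittig olefination.
- 12 comes from chroman-4-one 10 by removal of the C4 carbonyl oxygen.
- 10 comes from α-diazoketone 8. A Wolff shift moves C2 onto the diazo carbon (forms C2–C3), and the resulting ketene acylates C4a (forms C4–C4a). This closes ring B (the dihydropyran), the only ring that is built; ring A (the benzene ring) is bought in 1.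
- 8 comes from acid 6 and alcohol 4, and 4 from phenol 2 plus isoprene monoepoxide 3 by Pd-catalysed asymmetric allylic etherification, which sets C2 before the key step.
- Enabling feature: C2 is a hydrogen-free carbon bearing O1, and C4a is the only free position ortho to O1 on ring A (C8 carries the methyl) and is activated by O1. An acyl group on C2 can therefore be lengthened by one carbon with retention at C2 and then close onto C4a with no regiochemical choice.

Key step: step 5

Remark: both antipodes of the DACH-naphthyl bisphosphine ligand are commercial; the antipode that gives (R)-4 is assigned in the first run, because the sense of induction cannot be carried over safely from other nucleophiles.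

Remark: compounds 1, 3, 13 and 17 are taken as commercial; the pivalate on O6 is chosen because it is inert to the acidic steps 4, 5 and 7 and is removed in the final saponification.

**Route**

Step 1
Reactants: 1 2-methylbenzene-1,4-diol
Product: 2 4-hydroxy-3-methylphenyl pivalate
Conditions: PivCl (1.0 equiv), pyridine, CH2Cl2, −20 → 0 °C
Reagents that add atoms: pivaloyl chloride, CC(C)(C)C(=O)Cl
Why: O-acylation with a bulky acyl chloride should favour the hydroxyl remote from the ortho methyl group, and the regioisomer and the diester are removed by chromatography.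

Step 2
Reactants: 2 4-hydroxy-3-methylphenyl pivalate; 3 2-methyl-2-vinyloxirane (racemic)
Product: 4 4-{[(2R)-1-hydroxy-2-methylbut-3-en-2-yl]oxy}-3-methylphenyl pivalate
Conditions: Pd2(dba)3·CHCl3 (1 mol %), DACH-naphthyl bisphosphine ligand (3 mol %, antipode giving R), CH2Cl2, rt
Reagents that add atoms: none
Why: Tsuji–Trost-type asymmetric allylic etherification run as a dynamic kinetic asymmetric transformation: zerovalent palladium opens the racemic vinyl epoxide to π-allyl complexes that interconvert faster than they are trapped, the alkoxide hydrogen-bonds the phenol and steers it to the adjacent, fully substituted allyl terminus, and the chiral pocket of the ligand fixes C2 as R.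

Step 3
Reactants: 4 4-{[(2R)-1-hydroxy-2-methylbut-3-en-2-yl]oxy}-3-methylphenyl pivalate
Product: 6 (2R)-2-methyl-2-[2-methyl-4-(pivaloyloxy)phenoxy]but-3-enoic acid, via aldehyde 5 (not isolated)
Conditions: TEMPO (0.2 equiv), PhI(OAc)2 (2.2 equiv), MeCN/H2O (1:1), rt
Reagents that add atoms: water, O
Why: Oxoammonium (TEMPO) oxidation takes the primary alcohol to the non-enolisable aldehyde and, through its hydrate, to the acid; the vinyl group and aryl ester are inert and the quaternary C2 cannot epimerise.

Step 4
Reactants: 6 (2R)-2-methyl-2-[2-methyl-4-(pivaloyloxy)phenoxy]but-3-enoic acid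
Product: 8 4-{[(3R)-1-diazo-3-methyl-2-oxopent-4-en-3-yl]oxy}-3-methylphenyl pivalate, via acid chloride 7 (not isolated)
Conditions: (COCl)2, DMF (cat.), CH2Cl2, 0 °C → rt; then CH2N2 (excess), Et2O, 0 °C
Reagents that add atoms: oxalyl chloride, O=C(Cl)C(=O)Cl (chlorine of intermediate 7 only); diazomethane, C=[N+]=[N-]
Why: Acylation of diazomethane by the acid chloride (first stage of an Arndt–Eistert sequence), with excess diazomethane taking up the HCl; the carbonyl on C2 disfavours ionisation of the tertiary allylic ether and C2 has no hydrogen to lose.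

Step 5
Reactants: 8 4-{[(3R)-1-diazo-3-methyl-2-oxopent-4-en-3-yl]oxy}-3-methylphenyl pivalate
Product: 10 (2S)-2,8-dimethyl-4-oxo-2-vinylchroman-6-yl pivalate, via ketene 9 (not isolated)
Conditions: hν (450 nm LEDs), CH2Cl2 (0.02 M), −78 °C; then TfOH (1.2 equiv), −78 → −40 °C; NaHCO3 quench
Reagents that add atoms: none
Why: Irradiation of the s-Z diazoketone expels N2 with a concerted 1,2-shift of the quaternary carbon C2 from the acyl carbon (future C4) to the diazo carbon (future C3), which makes the C2–C3 bond with retention at C2 and gives ketene 9 (Wolff rearrangement, as in the Arndt–Eistert homologation of α-aryloxy acids); TfOH then protonates the ketene at C3 and the acylium ion acylates C4a, which makes the C4–C4a bond (Friedel–Crafts acylation, as in the cyclisation of 3-aryloxypropanoic acid derivatives to chroman-4-ones). Ring B is closed by a 6-exo-dig attack of C4a on the acylium carbon followed by loss of the C4a proton. No stereocentre is created: C2 is carried over unchanged in space, and its descriptor changes from R to S only because the vinyl group outranks C3 in 10. The step needs (a) the Wolff shift rather than carbene chemistry, secured by direct irradiation without copper, rhodium or silver salts, so that the vinylogous Wolff path through the C2 vinyl group, ylide formation at O1 and carbene attack on ring A are avoided; (b) a single acylation site, secured because C8, the other position ortho to O1, carries the methyl group and only the six-membered closure is free of strain; (c) an intact tertiary allylic ether, secured because the acid is added only after 8 is consumed and the acyl cation next to C2 disfavours ionisation of the C2–O1 bond. The pivalate on O6 leaves C5 and C7 less reactive than C4a, so intermolecular acylation should not compete at this dilution.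

Step 6
Reactants: 10 (2S)-2,8-dimethyl-4-oxo-2-vinylchroman-6-yl pivalate
Product: 11 (2S)-4-hydroxy-2,8-dimethyl-2-vinylchroman-6-yl pivalate (both C4 epimers)
Conditions: NaBH4, CeCl3·7H2O, MeOH, −20 °C
Reagents that add atoms: none
Why: Luche-type hydride reduction of the aryl ketone; the new C4 carbinol centre is formed without control, which does not matter because C4 becomes CH2 in step 7, and the cold, weakly basic medium should avoid retro-oxa-Michael opening at C2.

Step 7
Reactants: 11 (2S)-4-hydroxy-2,8-dimethyl-2-vinylchroman-6-yl pivalate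
Product: 12 (2S)-2,8-dimethyl-2-vinylchroman-6-yl pivalate
Conditions: Et3SiH (3 equiv), BF3·OEt2 (1.2 equiv), CH2Cl2, −78 °C
Reagents that add atoms: none
Why: Ionic hydrogenation: BF3 ionises the benzylic alcohol to a cation stabilised by O1 through C8a and the silane delivers hydride to C4, while the low temperature should spare the tertiary allylic ether at C2.

Step 8
Reactants: 13 pent-4-yn-1-ol
Product: 15 (4E)-5-iodo-4-methylpent-4-en-1-ol, via alkenylalane 14 (not isolated)
Conditions: AlMe3 (3 equiv), Cp2ZrCl2 (0.25 equiv), CH2Cl2, 0 °C → rt; then I2, THF, −30 → 0 °C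
Reagents that add atoms: trimethylaluminium, C[Al](C)C; iodine, II
Why: Negishi carboalumination adds methyl and aluminium syn across the alkyne with methyl on the internal carbon, and iodinolysis of the C–Al bond with retention gives the E vinyl iodide.

Step 9
Reactants: 15 (4E)-5-iodo-4-methylpent-4-en-1-ol
Product: 16 (4E)-5-iodo-4-methylpent-4-enal
Conditions: Dess–Martin periodinane, CH2Cl2, 0 °C → rt
Reagents that add atoms: none
Why: Dess–Martin oxidation stops at the aldehyde and leaves the vinyl iodide untouched.

Step 10
Reactants: 16 (4E)-5-iodo-4-methylpent-4-enal; 17 ethyl 2-(triphenyl-λ5-phosphanylidene)propanoate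
Product: 18 ethyl (2E,6E)-7-iodo-2,6-dimethylhepta-2,6-dienoate
Conditions: CH2Cl2, rt
Reagents that add atoms: none
Why: Wittig olefination with a stabilised, α-methyl ylide, which should give the E trisubstituted enoate.

Step 11
Reactants: 12 (2S)-2,8-dimethyl-2-vinylchroman-6-yl pivalate; 18 ethyl (2E,6E)-7-iodo-2,6-dimethylhepta-2,6-dienoate
Product: 20 ethyl (2E,6E)-9-[(2R)-2,8-dimethyl-6-(pivaloyloxy)chroman-2-yl]-2,6-dimethylnona-2,6-dienoate, via alkylborane 19 (not isolated)
Conditions: 9-BBN, THF, 0 °C → rt; then 18, Pd(dppf)Cl2·CH2Cl2 (5 mol %), AsPh3 (5 mol %), K3PO4 (aq.), DMF, rt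
Reagents that add atoms: 9-borabicyclo[3.3.1]nonane (9-BBN), B1C2CCCC1CCC2 (boron unit of intermediate 19 only)
Why: Anti-Markovnikov hydroboration of the vinyl group and B-alkyl Suzuki–Miyaura coupling with the vinyl iodide, which retains the E geometry and does not touch C2 (its descriptor becomes R only by the change in substituent ranking).

Step 12
Reactants: 20 ethyl (2E,6E)-9-[(2R)-2,8-dimethyl-6-(pivaloyloxy)chroman-2-yl]-2,6-dimethylnona-2,6-dienoate
Product: 21 (2E,6E)-9-[(2R)-6-hydroxy-2,8-dimethylchroman-2-yl]-2,6-dimethylnona-2,6-dienoic acid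
Conditions: LiOH·H2O, THF/MeOH/H2O (degassed), 45 °C; then 1 M HCl, 0 °C
Reagents that add atoms: lithium hydroxide, [Li+].[OH-]
Why: Saponification cleaves the ethyl enoate and the aryl pivalate in one operation, and exclusion of air protects the electron-rich chromanolate until acidification.

**Compound list**

1 | 2-methylbenzene-1,4-diol (methylhydroquinone) | Cc1cc(O)ccc1O | starting material
2 | 4-hydroxy-3-methylphenyl pivalate | Cc1cc(OC(=O)C(C)(C)C)ccc1O | intermediate
3 | 2-methyl-2-vinyloxirane (isoprene monoepoxide, racemic) | C=CC1(C)CO1 | starting material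
4 | 4-{[(2R)-1-hydroxy-2-methylbut-3-en-2-yl]oxy}-3-methylphenyl pivalate | C=C[C@](C)(CO)Oc1ccc(OC(=O)C(C)(C)C)cc1C | intermediate
5 | 3-methyl-4-{[(2R)-2-methyl-1-oxobut-3-en-2-yl]oxy}phenyl pivalate (aldehyde) | C=C[C@](C)(C=O)Oc1ccc(OC(=O)C(C)(C)C)cc1C | intermediate
6 | (2R)-2-methyl-2-[2-methyl-4-(pivaloyloxy)phenoxy]but-3-enoic acid | C=C[C@](C)(C(=O)O)Oc1ccc(OC(=O)C(C)(C)C)cc1C | intermediate
7 | (2R)-2-methyl-2-[2-methyl-4-(pivaloyloxy)phenoxy]but-3-enoyl chloride | C=C[C@](C)(C(=O)Cl)Oc1ccc(OC(=O)C(C)(C)C)cc1C | intermediate
8 | 4-{[(3R)-1-diazo-3-methyl-2-oxopent-4-en-3-yl]oxy}-3-methylphenyl pivalate | C=C[C@](C)(C(=O)C=[N+]=[N-])Oc1ccc(OC(=O)C(C)(C)C)cc1C | intermediate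
9 | 3-methyl-4-{[(3R)-3-methyl-1-oxopenta-1,4-dien-3-yl]oxy}phenyl pivalate (ketene) | C=C[C@](C)(C=C=O)Oc1ccc(OC(=O)C(C)(C)C)cc1C | intermediate
10 | (2S)-2,8-dimethyl-4-oxo-2-vinylchroman-6-yl pivalate | C=C[C@]1(C)CC(=O)c2cc(OC(=O)C(C)(C)C)cc(C)c2O1 | intermediate
11 | (2S)-4-hydroxy-2,8-dimethyl-2-vinylchroman-6-yl pivalate (both C4 epimers) | C=C[C@]1(C)CC(O)c2cc(OC(=O)C(C)(C)C)cc(C)c2O1 | intermediate
12 | (2S)-2,8-dimethyl-2-vinylchroman-6-yl pivalate | C=C[C@]1(C)CCc2cc(OC(=O)C(C)(C)C)cc(C)c2O1 | intermediate
13 | pent-4-yn-1-ol | C#CCCCO | starting material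
14 | dimethyl[(1E)-5-(dimethylalumanyloxy)-2-methylpent-1-en-1-yl]alumane (alkenylalane) | C[Al](C)OCCC/C(C)=C/[Al](C)C | intermediate
15 | (4E)-5-iodo-4-methylpent-4-en-1-ol | OCCC/C(C)=C/I | intermediate
16 | (4E)-5-iodo-4-methylpent-4-enal | O=CCC/C(C)=C/I | intermediate
17 | ethyl 2-(triphenyl-λ5-phosphanylidene)propanoate | CCOC(=O)C(C)=P(c1ccccc1)(c1ccccc1)c1ccccc1 | starting material
18 | ethyl (2E,6E)-7-iodo-2,6-dimethylhepta-2,6-dienoate | CCOC(=O)/C(C)=C/CC/C(C)=C/I | intermediate
19 | (2R)-2-[2-(9-borabicyclo[3.3.1]nonan-9-yl)ethyl]-2,8-dimethylchroman-6-yl pivalate (alkylborane) | C(C[C@]1(C)CCc2cc(OC(=O)C(C)(C)C)cc(C)c2O1)B1C2CCCC1CCC2 | intermediate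
20 | ethyl (2E,6E)-9-[(2R)-2,8-dimethyl-6-(pivaloyloxy)chroman-2-yl]-2,6-dimethylnona-2,6-dienoate | CCOC(=O)/C(C)=C/CC/C(C)=C/CC[C@]1(C)CCc2cc(OC(=O)C(C)(C)C)cc(C)c2O1 | intermediate
21 | (2E,6E)-9-[(2R)-6-hydroxy-2,8-dimethylchroman-2-yl]-2,6-dimethylnona-2,6-dienoic acid | C/C(=C\CC[C@]1(C)CCc2cc(O)cc(C)c2O1)CC/C=C(\C)C(=O)O | target

**Step count and risks**

Total step count: 12 steps. Longest linear sequence: 9 steps (steps 1 to 7, then 11 and 12).

Steps most likely to fail:

Step 5 (key step). The ketene may be lost before it is protonated, by dimerisation or by traces of water, or the photolysis may leak into carbene-type reactions, so that the acylium ion is not delivered cleanly to C4a. The fallback sets out from diazoketone 8 and returns to the route at chromanone 10, and it makes the two bonds in separate, standard operations. The Wolff rearrangement would be run by irradiation in THF/water, so that the ketene is taken up by water to give (3S)-3-methyl-3-[2-methyl-4-(pivaloyloxy)phenoxy]pent-4-enoic acid F1 (Arndt–Eistert homologation, retention at the migrating carbon). Oxalyl chloride would convert F1 into (3S)-3-methyl-3-[2-methyl-4-(pivaloyloxy)phenoxy]pent-4-enoyl chloride F2. F2 would then be cyclised in a discrete Friedel–Crafts acylation (SnCl4, CH2Cl2, −78 °C) to 10.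

Step 2. The phenol may attack the unsubstituted allyl terminus (linear ether), or the ortho methyl group may erode facial discrimination at the fully substituted terminus. The fallback sets out from phenol 2 and epoxide 3 and returns at alcohol 4, replacing asymmetric catalysis by resolution. An achiral catalyst, Pd(PPh3)4, would give racemic 4-[(1-hydroxy-2-methylbut-3-en-2-yl)oxy]-3-methylphenyl pivalate F3. F3 would be resolved by lipase-catalysed acetylation (lipase from Burkholderia cepacia, vinyl acetate, tert-butyl methyl ether), the enzyme being chosen in a screen so that the S alcohol is converted into 4-{[(2S)-1-acetoxy-2-methylbut-3-en-2-yl]oxy}-3-methylphenyl pivalate F4 and (R)-4 is left and separated by chromatography.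

Step 7. The Lewis acid may ionise the tertiary allylic ether at C2 (opening of ring B and loss of configuration), or the C4 cation may lose a proton from C3 to give the chromene instead of capturing hydride. The fallback sets out from chromanone 10, bypasses 11 and returns at 12 without any cation. Condensation with TsNHNH2 (EtOH, 60 °C) would give (2S)-2,8-dimethyl-4-[2-(4-methylphenylsulfonyl)hydrazinylidene]-2-vinylchroman-6-yl pivalate F5. Reduction of F5 with catecholborane (CHCl3, 0 °C) followed by NaOAc·3H2O at reflux would expel sulfinate and N2 and leave CH2 at C4.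

Further compounds
F1 | step 5 | (3S)-3-methyl-3-[2-methyl-4-(pivaloyloxy)phenoxy]pent-4-enoic acid | C=C[C@](C)(CC(=O)O)Oc1ccc(OC(=O)C(C)(C)C)cc1C
F2 | step 5 | (3S)-3-methyl-3-[2-methyl-4-(pivaloyloxy)phenoxy]pent-4-enoyl chloride | C=C[C@](C)(CC(=O)Cl)Oc1ccc(OC(=O)C(C)(C)C)cc1C
F3 | step 2 | racemic 4-[(1-hydroxy-2-methylbut-3-en-2-yl)oxy]-3-methylphenyl pivalate | C=CC(C)(CO)Oc1ccc(OC(=O)C(C)(C)C)cc1C
F4 | step 2 | 4-{[(2S)-1-acetoxy-2-methylbut-3-en-2-yl]oxy}-3-methylphenyl pivalate | C=C[C@@](C)(COC(C)=O)Oc1ccc(OC(=O)C(C)(C)C)cc1C
F5 | step 7 | (2S)-2,8-dimethyl-4-[2-(4-methylphenylsulfonyl)hydrazinylidene]-2-vinylchroman-6-yl pivalate | C=C[C@]1(C)CC(=NNS(=O)(=O)c2ccc(C)cc2)c2cc(OC(=O)C(C)(C)C)cc(C)c2O1
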